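**Retrosynthetic overview**
1. Both benzene rings are bought and no ring is formed. Ring A comes from 2-amino-5-bromophenol 1 (its bromine ends up para to the ether oxygen), activated through diazonium salt 2 as ortho-quinone diazide 3; ring B is 2,4-dibromophenol 4.
2. Key disconnection: the diaryl ether C–O bond of 5 (5-bromo-2-(2,4-dibromophenoxy)phenol) is cut to 3 + 4, a formal insertion of an ortho-hydroxyaryl carbene into the O–H bond of 4. The free ortho OH of the target is the former quinone carbonyl.
3. Last bonds made: the two C–Br bonds para and ortho to the free OH, installed on 5 with Br2 by way of monobromide 6, complete target 7.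

Assumption: the target SMILES has no stereocentre and the diaryl ether axis is not configurationally stable, so the compound is achiral and is made as drawn.

**Step 1**
Reactants: 1 2-amino-5-bromophenol
Product: 3 3-bromo-6-diazocyclohexa-2,4-dien-1-one, via 4-bromo-2-hydroxybenzenediazonium chloride 2 (not isolated)
Conditions: NaNO2 (1.05 equiv), 2 M aq HCl, 0 °C, 30 min; then NaHCO3 to pH 6–7, CH2Cl2 extraction, 0 °C, dark; dried (Na2SO4, 4 Å MS) and used as a 0.1 M CH2Cl2 solution, never concentrated (explosion hazard)
Reagents that add atoms: sodium nitrite, [Na+].[O-]N=O
Why: Diazotization of the aromatic amine followed by loss of the very acidic ortho OH proton of the diazonium ion gives the neutral, CH2Cl2-soluble ortho-quinone diazide (diazonium phenolate), the standard entry to this compound class; no stereocentre is involved.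

**Step 2**
Reactants: 3 3-bromo-6-diazocyclohexa-2,4-dien-1-one; 4 2,4-dibromophenol
Product: 5 5-bromo-2-(2,4-dibromophenoxy)phenol
Conditions: Rh2(OAc)4 (1 mol%), 4 (3 equiv, excess recovered), 4 Å MS, CH2Cl2, 25–40 °C, dark; 3 added by syringe pump over 4 h
Reagents that add atoms: none
Why: Proposed new method: dirhodium-catalysed O–H insertion of a monocyclic ortho-quinone diazide into an electron-poor ortho-bromophenol; the divalent rhodium carboxylate dimer expels N2 from 3 to give a rhodium-bound quinoid carbene that behaves as a 2-oxidoaryl cation, the phenol oxygen of 4 adds to the carbene carbon to give an oxonium ylide, and the proton moves to the neighbouring phenoxide oxygen through a five-membered transition state with rearomatisation as the driving force, so the ether bond and the free ortho OH are delivered in one event; C-arylation of 4 is disfavoured because its para position is blocked and its ring is deactivated, the C–Br bonds are inert to carbene-transfer catalysis, slow addition suppresses carbene dimerisation and double insertion, and mild temperature in the dark avoids the Wolff ring contraction of 3; closest known reaction type: Rh2(OAc)4-catalysed O–H insertion of alpha-diazocarbonyl compounds into phenols, together with rhodium- and iridium-catalysed quinoid-carbene transfer from diazonaphthoquinones in C–H arylation.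

**Step 3**
Reactants: 5 5-bromo-2-(2,4-dibromophenoxy)phenol
Product: 7 2,3,4-tribromo-6-(2,4-dibromophenoxy)phenol, via 4,5-dibromo-2-(2,4-dibromophenoxy)phenol 6 (not isolated)
Conditions: Br2 (2.1 equiv), AcOH, 20 °C, 2 h
Reagents that add atoms: bromine, BrBr
Why: Electrophilic aromatic substitution (phenol bromination) under substrate control: the free OH is the strongest donor and directs bromine to its para position (giving 6) and then to its ortho position, the only two sites it activates, while the remaining ring A position (activated only by the ether oxygen) and the doubly brominated ring B react much more slowly; no stereocentre is formed.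

**Compound list**
1 | 2-amino-5-bromophenol | Nc1ccc(Br)cc1O | starting material
2 | 4-bromo-2-hydroxybenzenediazonium chloride | Oc1cc(Br)ccc1[N+]#N.[Cl-] | intermediate
3 | 3-bromo-6-diazocyclohexa-2,4-dien-1-one (equally drawn as the 4-bromo-2-oxidobenzenediazonium zwitterion) | [N-]=[N+]=C1C=CC(Br)=CC1=O | intermediate
4 | 2,4-dibromophenol | Oc1ccc(Br)cc1Br | starting material
5 | 5-bromo-2-(2,4-dibromophenoxy)phenol | Oc1cc(Br)ccc1Oc1ccc(Br)cc1Br | intermediate
6 | 4,5-dibromo-2-(2,4-dibromophenoxy)phenol | Oc1cc(Br)c(Br)cc1Oc1ccc(Br)cc1Br | intermediate
7 | 2,3,4-tribromo-6-(2,4-dibromophenoxy)phenol | Oc1c(Oc2ccc(Br)cc2Br)cc(Br)c(Br)c1Br | target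

**Totals**
Total step count: 3. Longest linear sequence: 3 steps (1 → 3 → 5 → 7); 4 enters in step 2.

**Steps most likely to fail, with fallbacks**

Step 2 is the most likely to fail, because it is the proposed new step. The risks are carbene dimerisation, a second insertion into the OH of product 5, and ring contraction of 3. The fallback uses known chemistry only, sets out from 4 and comes back at 5. Compound 4 is heated with bought 5-bromo-2-fluorobenzaldehyde (O=Cc1cc(Br)ccc1F) and K2CO3 in N,N-dimethylacetamide at 120 °C. This is an SNAr reaction in which the fluoride is activated by the ortho formyl group, and it gives 5-bromo-2-(2,4-dibromophenoxy)benzaldehyde F1. Baeyer–Villiger oxidation of F1 with 3-chloroperbenzoic acid in CH2Cl2 gives 5-bromo-2-(2,4-dibromophenoxy)phenyl formate F2. KOH in MeOH/H2O at 20 °C cleaves the formate to 5.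

Step 1 is the next most likely to fail. The risk is that 3 is light- and heat-sensitive and may be lost during neutralisation, extraction and drying. The fallback sets out from 1 and comes back at 3. Compound 1 is diazotised under non-aqueous conditions (tert-butyl nitrite, HBF4·OEt2, EtOH, 0 °C, precipitation with Et2O) to isolate the storable salt 4-bromo-2-hydroxybenzenediazonium tetrafluoroborate F3. Just before use, the salt is stirred with powdered NaHCO3 in CH2Cl2 at 0 °C, and the resulting solution of 3 is cannula-filtered straight into the flask of step 2.

Step 3 is the least likely to fail. The risks are over-bromination at the last free ring A position and incomplete bromination at the hindered position between OH and Br. The fallback sets out from 5 and comes back at 7; it makes no compound outside the list (F0). The bromination is staged and reagent-controlled instead of a one-pot double substitution. N-bromosuccinimide (1.0 equiv) in MeCN at 0 °C gives the para-bromide 6, which is now isolated and purified. Compound 6 is then brominated with the tert-butylamine–Br2 complex (N-bromo-tert-butylamine) in toluene at −30 °C. This reagent is delivered through the phenol O–H and substitutes only ortho to a free OH, which gives 7.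

**Further compounds**
F1 | step 2 | 5-bromo-2-(2,4-dibromophenoxy)benzaldehyde | O=Cc1cc(Br)ccc1Oc1ccc(Br)cc1Br
F2 | step 2 | 5-bromo-2-(2,4-dibromophenoxy)phenyl formate | O=COc1cc(Br)ccc1Oc1ccc(Br)cc1Br
F3 | step 1 | 4-bromo-2-hydroxybenzenediazonium tetrafluoroborate | Oc1cc(Br)ccc1[N+]#N.F[B-](F)(F)F
F0 | step 3 | none | none
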